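In a one-step world each D lost would be Z gained, so a balance on D, charged in less than X or G, would give you Z directly.

| flask | D | X | G | Q | remark | time |
|---|---|---|---|---|---|---|
| teal | 15 mM | 1.1 equiv (in portions, 2) | 1.2 equiv | 22 mM | run made earlier; portions every 20 s |  |
| ash | 15 mM | 1.10 equiv (in portions, 2) | 1.20 equiv | 15.0 mM | the portions of X follow each other after 20 s, the first at the start | 5.0 min |
| oak | 5.0 mM | 1.10 equiv | 1.20 equiv | 15.0 mM | everything together at the start | 8.0 min |

teal run (percent of the D charged)

| time / s | Z / % | D / % |
|---|---|---|
| 10.0 | 0.4 | 84.5 |
| 12.0 | 0.4 | 81.9 |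
| 20.0 | 0.4 | 74.7 |
| 30.0 | 1.3 | 68.0 |
| 50.0 | 3.0 | 60.7 |
| 60.0 | 3.7 | 58.4 |
| 120 | 9.7 | 53.8 |

(standard deviation of a reading: 0.3 percentage points)

- where the amount of D changes, what is given in equivalents or mol% on it follows
- no earlier run changes the charge of Q; that part of a forecast is a guess

- which one finishes higher in amount of Z, in percent of the D charged ("neither" within 2 percentage points) (ash / oak / neither)
- amount of Z at the end, in percent of the D charged, ash
- amount of Z at the end, in percent of the D charged, oak

Teal refuses that world: at 120 s D stands at 53.8 % and Z at 9.7 %, so 36.5 % of the charge sits in something unread. Your loose ceiling for ash is the D lost, 46.2 %, if ash stalls as teal does. Your floor is teal's 9.7 %, if having 15.0 mM of Q rather than 22 mM does no harm, which is a guess.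

To tighten the ceiling, take the filling time, the time teal's last interval of Z growth would need to turn the whole D charge into Z: 16.7 min. If the rate does not climb, ash reaches 27.7 %. If Z needs two dissolved partners, the percentage rate scales with the charge, so oak stays under 16.0 %. These two brackets overlap, for ash's floor lies under oak's ceiling, so they prove no order. Ash's ceiling stands above oak's, so you would bet on ash, as a judgement and not a proof.

The forecast also says ash, with 40 % for ash and 3 % for oak, on the ground that “only excess X makes Z”. Its ash figure lies inside the loose bracket but above your tightened ceiling, and its oak figure lies under your oak ceiling.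

The flask gives 20.3 % for ash and 8.48 % for oak, so ash finishes higher. Ash stands under its tightened ceiling, and oak stands under its own.

    L + E → Z (k = 0.440 M⁻¹ s⁻¹)
    G + X → E (k = 2.30 M⁻¹ s⁻¹)
    D + G → L (k = 1.10 M⁻¹ s⁻¹)
    E + Q → J (k = 0.320 M⁻¹ s⁻¹)

In oak, E goes into J 12 times as fast as into Z at 0.700 min. At 8.00 min that ratio is still 5.2, while G, the limiting reagent, is down to 1.42 % of its charge. Now take the neighbour of oak charged with 6.0 mM of Q: the filling time holds no term in Q, so it gives the same 16.0 %. The computed neighbour ends at 12.8 %, under that ceiling and above oak.

The readings were generated by integration with made-up constants; noise was put on by code.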